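The isoflavone is disconnected at C4–C4a of the pyranone ring (ring C). Because O1, O5 and O7 sit mutually meta on ring A, the O1 ether of a 4-allyl-3,5-dimethoxyphenyl group has two equivalent ortho carbons. Intramolecular Friedel–Crafts acylation at either one forges C4–C4a, closes ring C and fixes the allyl handle at C6 in a single operation. The precursor is the Z 3-aryloxy-2-arylacrylic acid 11 (carboxyl cis to the aryloxy group), assembled from a metalation-derived 4-allylphenol and a Z enol tosylate of formylated methyl 4-methoxyphenylacetate. Demethylation, cross-metathesis with methacrolein and Luche reduction then finish the E-hydroxyprenyl side chain.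

Key step: step 8

Remark: compound 8 is drawn as its hydrogen-bonded Z enol tautomer. Compounds 9–11 are carried as the Z isomers expected from chelation-controlled tosylation and stereoretentive vinylic substitution. Any E isomer should converge in step 8, where the push–pull double bond is configurationally labile.

Step 1
Reactants: 1 3,5-dimethoxyphenol
Product: 2 (3,5-dimethoxyphenoxy)triisopropylsilane
Conditions: TIPSCl, imidazole, DMF, 0 °C → rt
Reagents that add atoms: triisopropylsilyl chloride, CC(C)[Si](Cl)(C(C)C)C(C)C
Why: Imidazole-promoted O-silylation masks the acidic phenol, and the bulky silyl group shields both carbons next to it so that the later metalation is steered to C4.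

Step 2
Reactants: 2 (3,5-dimethoxyphenoxy)triisopropylsilane; 3 allyl bromide
Product: 5 (4-allyl-3,5-dimethoxyphenoxy)triisopropylsilane, via aryllithium 4 (not isolated)
Conditions: n-BuLi, TMEDA, THF, 0 °C → rt; then allyl bromide, −78 °C → rt
Reagents that add atoms: none
Why: Directed ortho-metalation places lithium on the carbon flanked by the two coordinating methoxy groups (the hindered silyloxy group is a poor director), and the aryllithium then displaces bromide from allyl bromide, direct and allylic substitution giving the same product.

Step 3
Reactants: 5 (4-allyl-3,5-dimethoxyphenoxy)triisopropylsilane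
Product: 6 4-allyl-3,5-dimethoxyphenol
Conditions: TBAF, AcOH, THF, 0 °C → rt
Reagents that add atoms: none
Why: Fluoride-mediated desilylation, driven by Si–F bond formation, frees the phenol under buffered conditions that leave the allyl group and methyl ethers untouched.

Step 4
Reactants: 7 methyl 4-methoxyphenylacetate
Product: 8 methyl (Z)-3-hydroxy-2-(4-methoxyphenyl)acrylate
Conditions: NaH, HCO2Me, THF, 0 °C → rt; aq. HCl
Reagents that add atoms: methyl formate, COC=O
Why: Crossed Claisen condensation (C-formylation) of the arylacetate enolate with non-enolisable methyl formate is driven by deprotonation of the product to its stabilised enolate, and acidification should give the chelated Z enol.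

Step 5
Reactants: 8 methyl (Z)-3-hydroxy-2-(4-methoxyphenyl)acrylate
Product: 9 methyl (Z)-2-(4-methoxyphenyl)-3-(tosyloxy)acrylate
Conditions: TsCl, N-methylimidazole, LiOH, toluene, 0 °C
Reagents that add atoms: p-toluenesulfonyl chloride, Cc1ccc(cc1)S(Cl)(=O)=O
Why: O-Sulfonylation of the enolate by the N-sulfonylimidazolium formed from TsCl and N-methylimidazole; the lithium chelate between enolate oxygen and ester carbonyl is expected to deliver the Z enol tosylate (tosyloxy cis to the ester).

Step 6
Reactants: 6 4-allyl-3,5-dimethoxyphenol; 9 methyl (Z)-2-(4-methoxyphenyl)-3-(tosyloxy)acrylate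
Product: 10 methyl (Z)-3-(4-allyl-3,5-dimethoxyphenoxy)-2-(4-methoxyphenyl)acrylate
Conditions: K2CO3, MeCN, 0 °C → rt
Reagents that add atoms: none
Why: Nucleophilic vinylic substitution by addition–elimination, in which the phenoxide adds to the β-carbon of the acceptor-activated enol tosylate and tosylate leaves from a short-lived ester-stabilised carbanion, which is expected to retain the Z geometry.

Step 7
Reactants: 10 methyl (Z)-3-(4-allyl-3,5-dimethoxyphenoxy)-2-(4-methoxyphenyl)acrylate
Product: 11 (Z)-3-(4-allyl-3,5-dimethoxyphenoxy)-2-(4-methoxyphenyl)acrylic acid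
Conditions: LiOH·H2O, THF/MeOH/H2O, rt; then 1 M HCl to pH 3, 0 °C
Reagents that add atoms: lithium hydroxide (hydroxide oxygen), [Li+].[OH-]
Why: Saponification of the methyl ester by acyl substitution, the usual access to 3-aryloxyacrylic acids; the mild temperature limits hydroxide attack at the β-carbon, and the aryl methyl ethers and allyl group are inert.

Step 8
Reactants: 11 (Z)-3-(4-allyl-3,5-dimethoxyphenoxy)-2-(4-methoxyphenyl)acrylic acid
Product: 13 6-allyl-5,7-dimethoxy-3-(4-methoxyphenyl)-4H-chromen-4-one, via mixed anhydride 12 (not isolated)
Conditions: (CF3CO)2O, CH2Cl2, 0 °C → rt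
Reagents that add atoms: none
Why: Trifluoroacetic anhydride converts acid 11 into mixed anhydride 12, which reacts as an acylium ion held next to ring A; the carbon ortho to the ether oxygen attacks it and the Wheland intermediate loses a proton, giving the C4–C4a bond and the chromone. The closest known reaction type is the anhydride- or acid-mediated intramolecular Friedel–Crafts acylation of 3-aryloxyacrylic and 2-aryloxybenzoic acids to chromones and xanthones. The pyranone ring (ring C) closes by a 6-exo-trig acyl substitution at the anhydride carbonyl, with the arene carbon as nucleophile. No stereocentre is formed. The step needs regioselectivity on ring A and tolerance of the allyl group: the attacked carbon is ortho and para to the two methoxy groups, and because O1, O5 and O7 are mutually meta the two ortho carbons are mirror-equivalent, so either closure puts the allyl group at C6, while the non-aqueous, weakly acidic medium should leave the monosubstituted alkene alone. The Z geometry of 11 holds carboxyl and aryloxy on the same side, and any E isomer can equilibrate through the delocalised oxocarbenium/ketene-like acyl cation.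

Step 9
Reactants: 13 6-allyl-5,7-dimethoxy-3-(4-methoxyphenyl)-4H-chromen-4-one
Product: 14 6-allyl-5,7-dihydroxy-3-(4-hydroxyphenyl)-4H-chromen-4-one
Conditions: BBr3, CH2Cl2, −78 °C → rt; ice-water quench
Reagents that add atoms: none
Why: Lewis-acid ether cleavage, in which BBr3 coordinates each methoxy oxygen and bromide removes the methyl group by SN2 (the 5-methoxy group first, helped by chelation to the C4 carbonyl); the monosubstituted alkene is expected to survive with a cold quench, as in demethylations of allyl-substituted anisoles.

Step 10
Reactants: 14 6-allyl-5,7-dihydroxy-3-(4-hydroxyphenyl)-4H-chromen-4-one; 15 methacrolein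
Product: 16 (E)-4-[5,7-dihydroxy-3-(4-hydroxyphenyl)-4-oxo-4H-chromen-6-yl]-2-methylbut-2-enal
Conditions: second-generation Grubbs catalyst RuCl2(=CHPh)(PCy3)(H2IMes) (5 mol %), methacrolein (excess), CH2Cl2/THF, 40 °C
Reagents that add atoms: none
Why: Olefin cross-metathesis between the terminal allyl olefin and the electron-poor 1,1-disubstituted methacrolein should give the thermodynamically favoured E-trisubstituted enal (formyl trans to the benzylic CH2) with loss of ethene, and free phenols are tolerated by the ruthenium carbene.

Step 11
Reactants: 16 (E)-4-[5,7-dihydroxy-3-(4-hydroxyphenyl)-4-oxo-4H-chromen-6-yl]-2-methylbut-2-enal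
Product: 17 5,7-dihydroxy-6-[(E)-4-hydroxy-3-methylbut-2-en-1-yl]-3-(4-hydroxyphenyl)-4H-chromen-4-one
Conditions: NaBH4, CeCl3·7H2O, MeOH/THF, −40 → 0 °C; aq. NH4Cl
Reagents that add atoms: none
Why: Luche reduction, in which CeCl3-modified borohydride reduces the aldehyde 1,2-selectively and far faster than the hydrogen-bonded vinylogous-ester carbonyl C4 of the chromone; the E double bond set in step 10 is not touched.

Compound list
1 | 3,5-dimethoxyphenol | COc1cc(O)cc(OC)c1 | starting material
2 | (3,5-dimethoxyphenoxy)triisopropylsilane | COc1cc(O[Si](C(C)C)(C(C)C)C(C)C)cc(OC)c1 | intermediate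
3 | allyl bromide | C=CCBr | starting material
4 | [2,6-dimethoxy-4-(triisopropylsilyloxy)phenyl]lithium (formed in the flask) | [Li]c1c(OC)cc(O[Si](C(C)C)(C(C)C)C(C)C)cc1OC | intermediate
5 | (4-allyl-3,5-dimethoxyphenoxy)triisopropylsilane | C=CCc1c(OC)cc(O[Si](C(C)C)(C(C)C)C(C)C)cc1OC | intermediate
6 | 4-allyl-3,5-dimethoxyphenol | C=CCc1c(OC)cc(O)cc1OC | intermediate
7 | methyl 4-methoxyphenylacetate | COC(=O)Cc1ccc(OC)cc1 | starting material
8 | methyl (Z)-3-hydroxy-2-(4-methoxyphenyl)acrylate (enol of the α-formyl ester) | COC(=O)/C(=C\O)c1ccc(OC)cc1 | intermediate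
9 | methyl (Z)-2-(4-methoxyphenyl)-3-(tosyloxy)acrylate | COC(=O)/C(=C\OS(=O)(=O)c1ccc(C)cc1)c1ccc(OC)cc1 | intermediate
10 | methyl (Z)-3-(4-allyl-3,5-dimethoxyphenoxy)-2-(4-methoxyphenyl)acrylate | COC(=O)/C(=C\Oc1cc(OC)c(CC=C)c(OC)c1)c1ccc(OC)cc1 | intermediate
11 | (Z)-3-(4-allyl-3,5-dimethoxyphenoxy)-2-(4-methoxyphenyl)acrylic acid | OC(=O)/C(=C\Oc1cc(OC)c(CC=C)c(OC)c1)c1ccc(OC)cc1 | intermediate
12 | (Z)-3-(4-allyl-3,5-dimethoxyphenoxy)-2-(4-methoxyphenyl)acrylic trifluoroacetic anhydride (formed in the flask) | O=C(OC(=O)C(F)(F)F)/C(=C\Oc1cc(OC)c(CC=C)c(OC)c1)c1ccc(OC)cc1 | intermediate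
13 | 6-allyl-5,7-dimethoxy-3-(4-methoxyphenyl)-4H-chromen-4-one | C=CCc1c(OC)cc2occ(-c3ccc(OC)cc3)c(=O)c2c1OC | intermediate
14 | 6-allyl-5,7-dihydroxy-3-(4-hydroxyphenyl)-4H-chromen-4-one | C=CCc1c(O)cc2occ(-c3ccc(O)cc3)c(=O)c2c1O | intermediate
15 | methacrolein | C=C(C)C=O | starting material
16 | (E)-4-[5,7-dihydroxy-3-(4-hydroxyphenyl)-4-oxo-4H-chromen-6-yl]-2-methylbut-2-enal | C/C(=C\Cc1c(O)cc2occ(-c3ccc(O)cc3)c(=O)c2c1O)C=O | intermediate
17 | 5,7-dihydroxy-6-[(E)-4-hydroxy-3-methylbut-2-en-1-yl]-3-(4-hydroxyphenyl)-4H-chromen-4-one | C/C(=C\Cc1c(O)cc2occ(-c3ccc(O)cc3)c(=O)c2c1O)CO | target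

Total step count: 11 steps.
Longest linear sequence: 9 steps (steps 1–3 and 6–11, from 3,5-dimethoxyphenol); the arylacetate branch (steps 4–5) joins at step 6.

Steps most likely to fail

Step 8. The cyclisation may stall or divert through competing trifluoroacetylation of the very electron-rich ring A, through acid addition across the allyl double bond, or because E-configured acid fails to isomerise so that the acyl group never reaches the ring. The fallback abandons the C4–C4a closure and builds ring C by the deoxybenzoin sequence, which uses the same ring-A symmetry. It sets out from phenol 6, which is C-acylated ortho to the hydroxyl with 4-methoxyphenylacetic acid in BF3·OEt2 at moderate temperature (acylation with boron chelation of the ortho-hydroxy ketone) to give 1-(3-allyl-6-hydroxy-2,4-dimethoxyphenyl)-2-(4-methoxyphenyl)ethan-1-one F1. Heating F1 with N,N-dimethylformamide dimethyl acetal in toluene inserts C2 and closes the pyranone ring, returning to the route at 13.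

Step 6. The phenoxide may attack the sulfonyl sulfur instead of the β-carbon, which transfers the tosyl group and returns the enol, or the alkene geometry may scramble through a longer-lived carbanion. The fallback sets out from enol 8, which is converted with (COCl)2 and catalytic DMF in CH2Cl2 (Vilsmeier-type deoxychlorination) into methyl (Z)-3-chloro-2-(4-methoxyphenyl)acrylate F2. This vinyl chloride has no competing electrophilic site; addition–elimination with phenol 6 and K2CO3 in DMF displaces chloride and comes back to the route at 10.

Step 9. A freed ortho hydroxyl may close onto the allyl double bond under the acidic quench, hydrogen bromide may add to the alkene, or cleavage at O7 and O4' may remain incomplete. The fallback stages the deprotection and moves the harder cleavages to a non-acidic mechanism. It sets out from 13, where BCl3 in CH2Cl2 at −78 °C removes only the chelated 5-methyl ether to give 6-allyl-5-hydroxy-7-methoxy-3-(4-methoxyphenyl)-4H-chromen-4-one F3. The two remaining methyl ethers are then cleaved by SN2 attack of NaSEt in DMF at about 110 °C, with the chromone protected as its 5-phenoxide, returning to the route at 14.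

Further compounds
F1 | step 8 | 1-(3-allyl-6-hydroxy-2,4-dimethoxyphenyl)-2-(4-methoxyphenyl)ethan-1-one | C=CCc1c(OC)cc(O)c(C(=O)Cc2ccc(OC)cc2)c1OC
F2 | step 6 | methyl (Z)-3-chloro-2-(4-methoxyphenyl)acrylate | COC(=O)/C(=C\Cl)c1ccc(OC)cc1
F3 | step 9 | 6-allyl-5-hydroxy-7-methoxy-3-(4-methoxyphenyl)-4H-chromen-4-one | C=CCc1c(OC)cc2occ(-c3ccc(OC)cc3)c(=O)c2c1O
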